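**Retrosynthetic overview**
1. Target ⇐ desilylation and Markovnikov hydrobromination of a C14' isopropenyl group (C15'–Br made last) ⇐ 15-membered lactone closed by Yamaguchi lactonisation at C14'–OH.
2. Seco acid ⇐ Negishi C1'–C2' coupling of a benzylzinc with a cyclohexenyl triflate; the triflate masks the tetrasubstituted ring alkene during side-chain oxidation.
3. Side chain: C14' by CBS reduction of an isopropenyl ketone; C10'–Br/C11'–OH by Shi epoxidation and SN2 bromide opening; E-C10'=C11' and C12'–C14' by Johnson–Claisen rearrangement.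
4. Carbocycle: key C7'–C8' bond (quaternary carbon) by intermolecular Michael addition of 2-methylcyclohexane-1,3-dione to acrolein; then CBS desymmetrisation, Appel inversion (C6'–Br), methylation and enol triflation.
5. Ring order: the six-membered carbocycle comes with the starting dione; the macrolactone is the only ring formed (step 20).

Assumption and locants (one line): the configuration is taken exactly as in the SMILES; with C1' = benzylic CH2, C2'=C3' ring alkene, C6' ring CHBr, C7' quaternary C, C10' chain CHBr, C11' carbinol, C14' ester carbinol, C15' CMe2Br, the target is (6'S,7'S,10'R,11'S,14'S).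

**Step 1**
Reactants: 1 2-methylcyclohexane-1,3-dione; 2 acrolein
Product: 3 3-(1-methyl-2,6-dioxocyclohexyl)propanal
Conditions: H2O, rt, 24 h
Reagents that add atoms: none
Why: Intermolecular Michael addition of the stabilised dione enolate to acrolein forms the C7'–C8' bond and the (still prochiral) all-carbon quaternary centre, the doubly activated C–H being acidic enough for water alone to mediate it.

**Step 2**
Reactants: 3 3-(1-methyl-2,6-dioxocyclohexyl)propanal
Product: 4 2-[2-(1,3-dioxolan-2-yl)ethyl]-2-methylcyclohexane-1,3-dione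
Conditions: HOCH2CH2OH (1.1 equiv), p-TsOH·H2O (cat.), MgSO4, CH2Cl2, rt
Reagents that add atoms: ethylene glycol, OCCO
Why: Chemoselective acetalisation, because the unhindered aldehyde forms the dioxolane far faster than the two neopentyl-type ketones.

**Step 3**
Reactants: 4 2-[2-(1,3-dioxolan-2-yl)ethyl]-2-methylcyclohexane-1,3-dione
Product: 5 (2R,3R)-2-[2-(1,3-dioxolan-2-yl)ethyl]-3-hydroxy-2-methylcyclohexan-1-one
Conditions: (S)-1-methyl-3,3-diphenyltetrahydro-1H,3H-pyrrolo[1,2-c][1,3,2]oxazaborole (0.2 equiv), BH3·SMe2 (0.7 equiv), THF, −30 °C; MeOH quench; minor diastereomer removed by chromatography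
Reagents that add atoms: none
Why: CBS desymmetrising reduction in which the (S)-oxazaborolidine reduces one enantiotopic carbonyl to the (R)-carbinol with hydride entering syn to the small CH3, so OH ends cis to the side chain and C6' and the quaternary C7' are fixed together (the antipode of the familiar yeast ketol series).

**Step 4**
Reactants: 5 (2R,3R)-2-[2-(1,3-dioxolan-2-yl)ethyl]-3-hydroxy-2-methylcyclohexan-1-one
Product: 6 (2S,3S)-3-bromo-2-[2-(1,3-dioxolan-2-yl)ethyl]-2-methylcyclohexan-1-one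
Conditions: PPh3, CBr4, 2,6-lutidine, toluene, 0 → 60 °C
Reagents that add atoms: carbon tetrabromide, BrC(Br)(Br)Br
Why: Appel reaction in which bromide displaces the alkoxyphosphonium by SN2 with inversion at C6', placing Br cis to the C7' methyl, while the adjacent carbonyl disfavours cationic rearrangement.

**Step 5**
Reactants: 6 (2S,3S)-3-bromo-2-[2-(1,3-dioxolan-2-yl)ethyl]-2-methylcyclohexan-1-one
Product: 8 (2S,3S)-3-bromo-2-[2-(1,3-dioxolan-2-yl)ethyl]-2,6-dimethylcyclohexan-1-one (C6 epimers), via lithium enolate 7 (not isolated)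
Conditions: LiN(i-Pr)2, THF, −78 °C; MeI, −78 → −20 °C
Reagents that add atoms: iodomethane, CI; LiN(i-Pr)2, [Li+].CC(C)[N-]C(C)C (Li stays only in 7)
Why: Kinetic enolate alkylation that is regiospecific because only C3' carries enolisable hydrogens (the other α-carbon is quaternary), the new C3' centre being erased in the next step.

**Step 6**
Reactants: 8 (2S,3S)-3-bromo-2-[2-(1,3-dioxolan-2-yl)ethyl]-2,6-dimethylcyclohexan-1-one
Product: 10 (5S,6S)-5-bromo-6-[2-(1,3-dioxolan-2-yl)ethyl]-2,6-dimethylcyclohex-1-en-1-yl trifluoromethanesulfonate, via potassium enolate 9 (not isolated)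
Conditions: KN(SiMe3)2, THF, −78 → −20 °C; PhNTf2, −78 °C → rt
Reagents that add atoms: N-phenylbis(trifluoromethanesulfonimide), O=S(=O)(N(c1ccccc1)S(=O)(=O)C(F)(F)F)C(F)(F)F; KN(SiMe3)2, [K+].C[Si](C)(C)[N-][Si](C)(C)C (K stays only in 9)
Why: Enol triflate formation, where the only possible enolate is the tetrasubstituted one, so O-sulfonylation fixes the C2'=C3' position and gives an oxidation-resistant mask of the ring alkene.

**Step 7**
Reactants: 10 (5S,6S)-5-bromo-6-[2-(1,3-dioxolan-2-yl)ethyl]-2,6-dimethylcyclohex-1-en-1-yl trifluoromethanesulfonate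
Product: 11 (5S,6S)-5-bromo-2,6-dimethyl-6-(3-oxopropyl)cyclohex-1-en-1-yl trifluoromethanesulfonate
Conditions: 1 M HCl, THF, rt
Reagents that add atoms: water, O
Why: Acid-catalysed acetal hydrolysis frees the C10' aldehyde while enol triflate and alkyl bromide are inert to dilute acid.

**Step 8**
Reactants: 11 (5S,6S)-5-bromo-2,6-dimethyl-6-(3-oxopropyl)cyclohex-1-en-1-yl trifluoromethanesulfonate; 12 isopropenylmagnesium bromide
Product: 13 (5S,6S)-5-bromo-6-(3-hydroxy-4-methylpent-4-en-1-yl)-2,6-dimethylcyclohex-1-en-1-yl trifluoromethanesulfonate (carbinol epimers)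
Conditions: CH2=C(CH3)MgBr, THF, −78 °C; aq NH4Cl
Reagents that add atoms: none
Why: Grignard 1,2-addition to the aldehyde at low temperature brings in C11', its methyl and C12', and the carbinol configuration is irrelevant because the next step destroys it.

**Step 9**
Reactants: 13 (5S,6S)-5-bromo-6-(3-hydroxy-4-methylpent-4-en-1-yl)-2,6-dimethylcyclohex-1-en-1-yl trifluoromethanesulfonate; 14 triethyl orthoacetate
Product: 16 ethyl (4E)-7-[(1S,6S)-6-bromo-1,3-dimethyl-2-(trifluoromethanesulfonyloxy)cyclohex-2-en-1-yl]-4-methylhept-4-enoate, via ketene acetal 15 (not isolated)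
Conditions: CH3C(OEt)3 (solvent), EtCO2H (cat.), 140 °C, EtOH distilled off
Reagents that add atoms: none
Why: Johnson–Claisen rearrangement through a chair transition state with the side chain equatorial gives the E-trisubstituted C10'=C11' alkene and appends C13'–C14' as an ester.

**Step 10**
Reactants: 16 ethyl (4E)-7-[(1S,6S)-6-bromo-1,3-dimethyl-2-(trifluoromethanesulfonyloxy)cyclohex-2-en-1-yl]-4-methylhept-4-enoate
Product: 17 (4E)-7-[(1S,6S)-6-bromo-1,3-dimethyl-2-(trifluoromethanesulfonyloxy)cyclohex-2-en-1-yl]-N-methoxy-N,4-dimethylhept-4-enamide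
Conditions: MeNH(OMe)·HCl, i-PrMgCl, THF, −20 → 0 °C
Reagents that add atoms: N,O-dimethylhydroxylamine hydrochloride, CNOC.Cl
Why: Aminolysis of the ester by the chloromagnesium amide gives the Weinreb amide, which later guarantees a single organometallic addition.

**Step 11**
Reactants: 17 (4E)-7-[(1S,6S)-6-bromo-1,3-dimethyl-2-(trifluoromethanesulfonyloxy)cyclohex-2-en-1-yl]-N-methoxy-N,4-dimethylhept-4-enamide
Product: 18 3-[(2S,3S)-3-{2-[(1S,6S)-6-bromo-1,3-dimethyl-2-(trifluoromethanesulfonyloxy)cyclohex-2-en-1-yl]ethyl}-2-methyloxiran-2-yl]-N-methoxy-N-methylpropanamide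
Conditions: 1,2:4,5-di-O-isopropylidene-β-L-erythro-2,3-hexodiulo-2,6-pyranose (0.3 equiv), KHSO5 (as 2KHSO5·KHSO4·K2SO4), K2CO3, Bu4NHSO4, Na2B4O7/Na2EDTA buffer, MeCN/CH2(OMe)2/H2O, 0 °C
Reagents that add atoms: potassium peroxymonosulfate, [K+].[O-]S(=O)(=O)OO
Why: Shi asymmetric epoxidation, in which the dioxirane of the L-series ketone attacks the E-trisubstituted alkene through the spiro transition state to give the (10'S,11'S)-epoxide under reagent control while the electron-poor enol triflate alkene is not oxidised.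

**Step 12**
Reactants: 18 3-[(2S,3S)-3-{2-[(1S,6S)-6-bromo-1,3-dimethyl-2-(trifluoromethanesulfonyloxy)cyclohex-2-en-1-yl]ethyl}-2-methyloxiran-2-yl]-N-methoxy-N-methylpropanamide; 12 isopropenylmagnesium bromide
Product: 19 1-[(2S,3S)-3-{2-[(1S,6S)-6-bromo-1,3-dimethyl-2-(trifluoromethanesulfonyloxy)cyclohex-2-en-1-yl]ethyl}-2-methyloxiran-2-yl]-4-methylpent-4-en-3-one
Conditions: CH2=C(CH3)MgBr, THF, −40 → 0 °C; cold aq NH4Cl
Reagents that add atoms: none
Why: Weinreb ketone synthesis, where the chelated tetrahedral intermediate stops at mono-addition to give the isopropenyl ketone (C15' and its carbons) and the trisubstituted epoxide survives the cold Grignard reagent.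

**Step 13**
Reactants: 19 1-[(2S,3S)-3-{2-[(1S,6S)-6-bromo-1,3-dimethyl-2-(trifluoromethanesulfonyloxy)cyclohex-2-en-1-yl]ethyl}-2-methyloxiran-2-yl]-4-methylpent-4-en-3-one
Product: 20 (6S,7R)-7-bromo-9-[(1S,6S)-6-bromo-1,3-dimethyl-2-(trifluoromethanesulfonyloxy)cyclohex-2-en-1-yl]-6-hydroxy-2,6-dimethylnon-1-en-3-one
Conditions: Li2NiBr4 (0.4 M in THF), THF, 0 °C → rt; pH 7 buffer
Reagents that add atoms: Li2NiBr4, [Li+].[Li+].[Ni+2].[Br-].[Br-].[Br-].[Br-]
Why: Regioselective SN2 epoxide opening by soft bromide at the less substituted C10' with inversion gives the (10'R)-bromide and leaves the (11'S)-tertiary alcohol untouched.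

**Step 14**
Reactants: 20 (6S,7R)-7-bromo-9-[(1S,6S)-6-bromo-1,3-dimethyl-2-(trifluoromethanesulfonyloxy)cyclohex-2-en-1-yl]-6-hydroxy-2,6-dimethylnon-1-en-3-one
Product: 21 (6S,7R)-7-bromo-9-[(1S,6S)-6-bromo-1,3-dimethyl-2-(trifluoromethanesulfonyloxy)cyclohex-2-en-1-yl]-2,6-dimethyl-6-(triethylsilyloxy)non-1-en-3-one
Conditions: Et3SiOTf, 2,6-lutidine, CH2Cl2, −78 °C
Reagents that add atoms: triethylsilyl trifluoromethanesulfonate, CC[Si](CC)(CC)OS(=O)(=O)C(F)(F)F
Why: Silylation of the tertiary alcohol with the silyl triflate blocks base-induced reclosure of the bromohydrin to the epoxide in all later steps.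

**Step 15**
Reactants: 21 (6S,7R)-7-bromo-9-[(1S,6S)-6-bromo-1,3-dimethyl-2-(trifluoromethanesulfonyloxy)cyclohex-2-en-1-yl]-2,6-dimethyl-6-(triethylsilyloxy)non-1-en-3-one
Product: 22 (3S,6S,7R)-7-bromo-9-[(1S,6S)-6-bromo-1,3-dimethyl-2-(trifluoromethanesulfonyloxy)cyclohex-2-en-1-yl]-2,6-dimethyl-6-(triethylsilyloxy)non-1-en-3-ol
Conditions: (R)-1-methyl-3,3-diphenyltetrahydro-1H,3H-pyrrolo[1,2-c][1,3,2]oxazaborole (0.3 equiv), catecholborane, toluene, −78 °C
Reagents that add atoms: none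
Why: CBS reduction in which the isopropenyl group acts as the large substituent, so the (R)-oxazaborolidine delivers hydride to give the (14'S)-allylic alcohol by clean 1,2-reduction.

**Step 16**
Reactants: 23 methyl 4-hydroxy-3-methylbenzoate
Product: 24 methyl 3-methyl-4-(triisopropylsilyloxy)benzoate
Conditions: i-Pr3SiCl, imidazole, DMF, rt
Reagents that add atoms: triisopropylsilyl chloride, CC(C)[Si](Cl)(C(C)C)C(C)C
Why: Standard phenol silylation giving an ether that survives organozinc formation, tin-mediated ester hydrolysis and acylation conditions yet falls to fluoride at the end.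

**Step 17**
Reactants: 24 methyl 3-methyl-4-(triisopropylsilyloxy)benzoate
Product: 25 methyl 3-(bromomethyl)-4-(triisopropylsilyloxy)benzoate
Conditions: NBS, 2,2'-azobis(2-methylpropionitrile) (cat.), PhCF3, 80 °C
Reagents that add atoms: N-bromosuccinimide, O=C1CCC(=O)N1Br
Why: Wohl–Ziegler radical bromination is selective for the benzylic methyl because the ester-deactivated ring resists electrophilic bromination.

**Step 18**
Reactants: 25 methyl 3-(bromomethyl)-4-(triisopropylsilyloxy)benzoate; 22 (3S,6S,7R)-7-bromo-9-[(1S,6S)-6-bromo-1,3-dimethyl-2-(trifluoromethanesulfonyloxy)cyclohex-2-en-1-yl]-2,6-dimethyl-6-(triethylsilyloxy)non-1-en-3-ol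
Product: 27 methyl 3-{[(5S,6S)-5-bromo-6-[(3R,4S,7S)-3-bromo-7-hydroxy-4,8-dimethyl-4-(triethylsilyloxy)non-8-en-1-yl]-2,6-dimethylcyclohex-1-en-1-yl]methyl}-4-(triisopropylsilyloxy)benzoate, via benzylzinc bromide 26 (not isolated)
Conditions: 25, Zn dust, LiCl, THF, 0 °C → rt; then 22, Pd(OAc)2 (5 mol %), 2-dicyclohexylphosphino-2',6'-dimethoxybiphenyl (10 mol %), THF, 40 °C
Reagents that add atoms: zinc, [Zn] (stays only in 26)
Why: Negishi coupling, in which zinc inserts selectively into the benzylic C–Br bond and palladium-catalysed sp3–sp2 coupling with the enol triflate forms C1'–C2' and unveils the tetrasubstituted alkene, the organozinc tolerating ester, secondary bromides and the free hydroxyl.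

**Step 19**
Reactants: 27 methyl 3-{[(5S,6S)-5-bromo-6-[(3R,4S,7S)-3-bromo-7-hydroxy-4,8-dimethyl-4-(triethylsilyloxy)non-8-en-1-yl]-2,6-dimethylcyclohex-1-en-1-yl]methyl}-4-(triisopropylsilyloxy)benzoate
Product: 28 3-{[(5S,6S)-5-bromo-6-[(3R,4S,7S)-3-bromo-7-hydroxy-4,8-dimethyl-4-(triethylsilyloxy)non-8-en-1-yl]-2,6-dimethylcyclohex-1-en-1-yl]methyl}-4-(triisopropylsilyloxy)benzoic acid
Conditions: Me3SnOH, ClCH2CH2Cl, 80 °C; 0.1 M HCl wash
Reagents that add atoms: trimethyltin hydroxide, C[Sn](C)(C)O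
Why: Tin hydroxide-mediated hydrolysis cleaves the methyl ester under near-neutral conditions that leave both silyl ethers and both alkyl bromides intact.

**Step 20**
Reactants: 28 3-{[(5S,6S)-5-bromo-6-[(3R,4S,7S)-3-bromo-7-hydroxy-4,8-dimethyl-4-(triethylsilyloxy)non-8-en-1-yl]-2,6-dimethylcyclohex-1-en-1-yl]methyl}-4-(triisopropylsilyloxy)benzoic acid
Product: 30 (6'S,7'S,10'R,11'S,14'S)-14'-isopropenyl macrolactone (aryl OSi(i-Pr)3; C11' OSiEt3; 6',10'-dibromide), via mixed anhydride 29 (not isolated)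
Conditions: 2,4,6-Cl3C6H2COCl, Et3N, THF, rt; then slow addition to 4-(dimethylamino)pyridine, toluene (1 mM), 60 °C
Reagents that add atoms: 2,4,6-trichlorobenzoyl chloride, O=C(Cl)c1c(Cl)cc(Cl)cc1Cl (stays only in 29)
Why: Yamaguchi macrolactonisation, where the mixed anhydride acylates the unhindered secondary allylic C14'–OH at high dilution and closes the 15-membered ring with retention at C14'.

**Step 21**
Reactants: 30 (6'S,7'S,10'R,11'S,14'S)-14'-isopropenyl macrolactone (aryl OSi(i-Pr)3; C11' OSiEt3; 6',10'-dibromide)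
Product: 31 bromophycolide A bis-silyl ether (aryl OSi(i-Pr)3; C11' OSiEt3)
Conditions: Co(acac)2 (0.25 equiv), t-BuOOH (0.25 equiv), Et3SiH, TsBr, n-PrOH/CH2Cl2, rt
Reagents that add atoms: p-toluenesulfonyl bromide, Cc1ccc(cc1)S(=O)(=O)Br
Why: Markovnikov hydrobromination by hydrogen-atom transfer (Mukaiyama type), in which the cobalt hydride gives H to the 1,1-disubstituted alkene much faster than to the hindered tetrasubstituted ring alkene and the tertiary radical takes Br from TsBr, so the C15' bromide forms without ionic intermediates and C14' is untouched.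

**Step 22**
Reactants: 31 bromophycolide A bis-silyl ether (aryl OSi(i-Pr)3; C11' OSiEt3)
Product: 32 bromophycolide A
Conditions: HF·pyridine, pyridine, THF, 0 °C → rt
Reagents that add atoms: none
Why: Fluoride-mediated desilylation under buffered, non-basic conditions removes both silyl ethers without closing the bromohydrin or ionising the tertiary bromide.

**Compound list**
1 | 2-methylcyclohexane-1,3-dione | CC1C(=O)CCCC1=O | starting material
2 | acrolein (prop-2-enal) | C=CC=O | starting material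
3 | 3-(1-methyl-2,6-dioxocyclohexyl)propanal | CC1(CCC=O)C(=O)CCCC1=O | intermediate
4 | 2-[2-(1,3-dioxolan-2-yl)ethyl]-2-methylcyclohexane-1,3-dione | CC1(CCC2OCCO2)C(=O)CCCC1=O | intermediate
5 | (2R,3R)-2-[2-(1,3-dioxolan-2-yl)ethyl]-3-hydroxy-2-methylcyclohexan-1-one (OH cis to side chain) | C1COC(O1)CC[C@]2(C)[C@H](O)CCCC2=O | intermediate
6 | (2S,3S)-3-bromo-2-[2-(1,3-dioxolan-2-yl)ethyl]-2-methylcyclohexan-1-one (Br cis to CH3) | C1COC(O1)CC[C@]2(C)[C@@H](Br)CCCC2=O | intermediate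
7 | lithium (5S,6S)-5-bromo-6-[2-(1,3-dioxolan-2-yl)ethyl]-6-methylcyclohex-1-en-1-olate | C1COC(O1)CC[C@]2(C)[C@@H](Br)CCC=C2O[Li] | intermediate
8 | (2S,3S)-3-bromo-2-[2-(1,3-dioxolan-2-yl)ethyl]-2,6-dimethylcyclohexan-1-one (C6 epimers) | C1COC(O1)CC[C@]2(C)[C@@H](Br)CCC(C)C2=O | intermediate
9 | potassium (5S,6S)-5-bromo-6-[2-(1,3-dioxolan-2-yl)ethyl]-2,6-dimethylcyclohex-1-en-1-olate | C1COC(O1)CC[C@]2(C)[C@@H](Br)CCC(C)=C2O[K] | intermediate
10 | (5S,6S)-5-bromo-6-[2-(1,3-dioxolan-2-yl)ethyl]-2,6-dimethylcyclohex-1-en-1-yl trifluoromethanesulfonate | C1COC(O1)CC[C@]2(C)[C@@H](Br)CCC(C)=C2OS(=O)(=O)C(F)(F)F | intermediate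
11 | (5S,6S)-5-bromo-2,6-dimethyl-6-(3-oxopropyl)cyclohex-1-en-1-yl trifluoromethanesulfonate | O=CCC[C@]1(C)[C@@H](Br)CCC(C)=C1OS(=O)(=O)C(F)(F)F | intermediate
12 | isopropenylmagnesium bromide | C=C(C)[Mg]Br | starting material
13 | (5S,6S)-5-bromo-6-(3-hydroxy-4-methylpent-4-en-1-yl)-2,6-dimethylcyclohex-1-en-1-yl trifluoromethanesulfonate (carbinol epimers) | C=C(C)C(O)CC[C@]1(C)[C@@H](Br)CCC(C)=C1OS(=O)(=O)C(F)(F)F | intermediate
14 | triethyl orthoacetate | CCOC(C)(OCC)OCC | starting material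
15 | 1-ethoxyvinyl ether of 13 (mixed ketene acetal) | C=C(OCC)OC(C(C)=C)CC[C@]1(C)[C@@H](Br)CCC(C)=C1OS(=O)(=O)C(F)(F)F | intermediate
16 | ethyl (4E)-7-[(1S,6S)-6-bromo-1,3-dimethyl-2-(trifluoromethanesulfonyloxy)cyclohex-2-en-1-yl]-4-methylhept-4-enoate | CCOC(=O)CC/C(C)=C/CC[C@]1(C)[C@@H](Br)CCC(C)=C1OS(=O)(=O)C(F)(F)F | intermediate
17 | (4E)-7-[(1S,6S)-6-bromo-1,3-dimethyl-2-(trifluoromethanesulfonyloxy)cyclohex-2-en-1-yl]-N-methoxy-N,4-dimethylhept-4-enamide | CON(C)C(=O)CC/C(C)=C/CC[C@]1(C)[C@@H](Br)CCC(C)=C1OS(=O)(=O)C(F)(F)F | intermediate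
18 | 3-[(2S,3S)-3-{2-[(1S,6S)-6-bromo-1,3-dimethyl-2-(trifluoromethanesulfonyloxy)cyclohex-2-en-1-yl]ethyl}-2-methyloxiran-2-yl]-N-methoxy-N-methylpropanamide | CON(C)C(=O)CC[C@]2(C)O[C@H]2CC[C@]1(C)[C@@H](Br)CCC(C)=C1OS(=O)(=O)C(F)(F)F | intermediate
19 | 1-[(2S,3S)-3-{2-[(1S,6S)-6-bromo-1,3-dimethyl-2-(trifluoromethanesulfonyloxy)cyclohex-2-en-1-yl]ethyl}-2-methyloxiran-2-yl]-4-methylpent-4-en-3-one | C=C(C)C(=O)CC[C@]2(C)O[C@H]2CC[C@]1(C)[C@@H](Br)CCC(C)=C1OS(=O)(=O)C(F)(F)F | intermediate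
20 | (6S,7R)-7-bromo-9-[(1S,6S)-6-bromo-1,3-dimethyl-2-(trifluoromethanesulfonyloxy)cyclohex-2-en-1-yl]-6-hydroxy-2,6-dimethylnon-1-en-3-one | C=C(C)C(=O)CC[C@](C)(O)[C@H](Br)CC[C@]1(C)[C@@H](Br)CCC(C)=C1OS(=O)(=O)C(F)(F)F | intermediate
21 | (6S,7R)-7-bromo-9-[(1S,6S)-6-bromo-1,3-dimethyl-2-(trifluoromethanesulfonyloxy)cyclohex-2-en-1-yl]-2,6-dimethyl-6-(triethylsilyloxy)non-1-en-3-one | C=C(C)C(=O)CC[C@](C)(O[Si](CC)(CC)CC)[C@H](Br)CC[C@]1(C)[C@@H](Br)CCC(C)=C1OS(=O)(=O)C(F)(F)F | intermediate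
22 | (3S,6S,7R)-7-bromo-9-[(1S,6S)-6-bromo-1,3-dimethyl-2-(trifluoromethanesulfonyloxy)cyclohex-2-en-1-yl]-2,6-dimethyl-6-(triethylsilyloxy)non-1-en-3-ol | C=C(C)[C@@H](O)CC[C@](C)(O[Si](CC)(CC)CC)[C@H](Br)CC[C@]1(C)[C@@H](Br)CCC(C)=C1OS(=O)(=O)C(F)(F)F | intermediate
23 | methyl 4-hydroxy-3-methylbenzoate | COC(=O)c1ccc(O)c(C)c1 | starting material
24 | methyl 3-methyl-4-(triisopropylsilyloxy)benzoate | COC(=O)c1ccc(O[Si](C(C)C)(C(C)C)C(C)C)c(C)c1 | intermediate
25 | methyl 3-(bromomethyl)-4-(triisopropylsilyloxy)benzoate | COC(=O)c1ccc(O[Si](C(C)C)(C(C)C)C(C)C)c(CBr)c1 | intermediate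
26 | [5-(methoxycarbonyl)-2-(triisopropylsilyloxy)benzyl]zinc bromide | COC(=O)c1ccc(O[Si](C(C)C)(C(C)C)C(C)C)c(C[Zn]Br)c1 | intermediate
27 | methyl 3-{[(5S,6S)-5-bromo-6-[(3R,4S,7S)-3-bromo-7-hydroxy-4,8-dimethyl-4-(triethylsilyloxy)non-8-en-1-yl]-2,6-dimethylcyclohex-1-en-1-yl]methyl}-4-(triisopropylsilyloxy)benzoate | C=C(C)[C@@H](O)CC[C@](C)(O[Si](CC)(CC)CC)[C@H](Br)CC[C@]1(C)[C@@H](Br)CCC(C)=C1Cc1cc(ccc1O[Si](C(C)C)(C(C)C)C(C)C)C(=O)OC | intermediate
28 | corresponding benzoic acid (seco acid) | C=C(C)[C@@H](O)CC[C@](C)(O[Si](CC)(CC)CC)[C@H](Br)CC[C@]1(C)[C@@H](Br)CCC(C)=C1Cc1cc(ccc1O[Si](C(C)C)(C(C)C)C(C)C)C(=O)O | intermediate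
29 | mixed anhydride of 28 with 2,4,6-trichlorobenzoic acid | C=C(C)[C@@H](O)CC[C@](C)(O[Si](CC)(CC)CC)[C@H](Br)CC[C@]1(C)[C@@H](Br)CCC(C)=C1Cc1cc(ccc1O[Si](C(C)C)(C(C)C)C(C)C)C(=O)OC(=O)c1c(Cl)cc(Cl)cc1Cl | intermediate
30 | (6'S,7'S,10'R,11'S,14'S)-14'-isopropenyl macrolactone: bromophycolide A skeleton with CH2=C(CH3)– on C14' in place of CMe2Br, aryl OSi(i-Pr)3, C11' OSiEt3 | CC1=C2Cc3cc(ccc3O[Si](C(C)C)(C(C)C)C(C)C)C(=O)O[C@H](C(C)=C)CC[C@](C)(O[Si](CC)(CC)CC)[C@H](Br)CC[C@]2(C)[C@@H](Br)CC1 | intermediate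
31 | bromophycolide A bis-silyl ether (aryl OSi(i-Pr)3, C11' OSiEt3) | CC1=C2Cc3cc(ccc3O[Si](C(C)C)(C(C)C)C(C)C)C(=O)O[C@H](C(C)(C)Br)CC[C@](C)(O[Si](CC)(CC)CC)[C@H](Br)CC[C@]2(C)[C@@H](Br)CC1 | intermediate
32 | bromophycolide A | CC1=C2Cc3cc(ccc3O)C(=O)O[C@H](C(C)(C)Br)CC[C@](C)(O)[C@H](Br)CC[C@]2(C)[C@@H](Br)CC1 | target

**Totals**
Total step count: 22. Longest linear sequence: 20 steps (steps 1–15, then 18–22; steps 16–17 prepare the aryl partner).

**Three steps most likely to fail, with fallbacks**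

Step 4 (SN2 bromination at the neopentyl C6' carbinol; elimination or no reaction are the risks). The fallback sets out from 5 and comes back at 10. The displacement is moved to a ring that already carries the sp2 C2' and uses a sulfonate leaving group. Ketol 5 is silylated (t-BuMe2SiCl, imidazole, DMF) to the silyl ether F1. This is methylated (LiN(i-Pr)2, MeI) to the dimethyl ketone F2 and converted (KN(SiMe3)2, PhNTf2) into the enol triflate F3. HF·pyridine in THF then frees the alcohol F4 without touching the dioxolane. Tf2O and pyridine at −40 °C give the alkyl triflate F5, and Bu4NBr in toluene displaces it with inversion to give 10.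

Step 20 (macrolactonisation; oligomerisation or a seco acid that resists closure). The fallback sets out from 21 and comes back at 30. It activates the alcohol instead of the acid. Ketone 21 is reduced with the (S)-oxazaborolidine and catecholborane to the (14'R)-alcohol F6. Negishi coupling with 26 as in step 18 gives the ester F7, and Me3SnOH gives the epimeric seco acid F8. Mitsunobu lactonisation (PPh3, diisopropyl azodicarboxylate, toluene, high dilution, 0 °C) closes the ring with inversion at C14', which delivers 30.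

Step 21 (hydrogen-atom-transfer hydrobromination; the risks are incomplete chemoselectivity or poor bromine transfer). The fallback sets out from 30 and comes back at 31. It replaces the radical bromine transfer by hydration followed by ionic substitution. Oxymercuration–demercuration (Hg(OAc)2, THF/H2O; then NaBH4, NaOH) hydrates only the unhindered 1,1-disubstituted alkene to the tertiary alcohol F9. Me3SiBr in CH2Cl2 at −40 °C then ionises the tertiary carbinol with anchimeric help from the neighbouring ester (aryl-dioxolan-2-ylium ion). Bromide opens this ion at the tertiary carbon, so C14' keeps its configuration and 31 results.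

**Further compounds**
F1 | step 4 | (2R,3R)-3-(tert-butyldimethylsilyloxy)-2-[2-(1,3-dioxolan-2-yl)ethyl]-2-methylcyclohexan-1-one | C1COC(O1)CC[C@]2(C)[C@H](O[Si](C)(C)C(C)(C)C)CCCC2=O
F2 | step 4 | (2R,3R)-3-(tert-butyldimethylsilyloxy)-2-[2-(1,3-dioxolan-2-yl)ethyl]-2,6-dimethylcyclohexan-1-one (C6 epimers) | C1COC(O1)CC[C@]2(C)[C@H](O[Si](C)(C)C(C)(C)C)CCC(C)C2=O
F3 | step 4 | (5R,6R)-5-(tert-butyldimethylsilyloxy)-6-[2-(1,3-dioxolan-2-yl)ethyl]-2,6-dimethylcyclohex-1-en-1-yl trifluoromethanesulfonate | C1COC(O1)CC[C@]2(C)[C@H](O[Si](C)(C)C(C)(C)C)CCC(C)=C2OS(=O)(=O)C(F)(F)F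
F4 | step 4 | (5R,6R)-6-[2-(1,3-dioxolan-2-yl)ethyl]-5-hydroxy-2,6-dimethylcyclohex-1-en-1-yl trifluoromethanesulfonate | C1COC(O1)CC[C@]2(C)[C@H](O)CCC(C)=C2OS(=O)(=O)C(F)(F)F
F5 | step 4 | (5R,6R)-6-[2-(1,3-dioxolan-2-yl)ethyl]-2,6-dimethyl-5-(trifluoromethanesulfonyloxy)cyclohex-1-en-1-yl trifluoromethanesulfonate | C1COC(O1)CC[C@]2(C)[C@H](OS(=O)(=O)C(F)(F)F)CCC(C)=C2OS(=O)(=O)C(F)(F)F
F6 | step 20 | (3R,6S,7R)-7-bromo-9-[(1S,6S)-6-bromo-1,3-dimethyl-2-(trifluoromethanesulfonyloxy)cyclohex-2-en-1-yl]-2,6-dimethyl-6-(triethylsilyloxy)non-1-en-3-ol (C14' epimer of 22) | C=C(C)[C@H](O)CC[C@](C)(O[Si](CC)(CC)CC)[C@H](Br)CC[C@]1(C)[C@@H](Br)CCC(C)=C1OS(=O)(=O)C(F)(F)F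
F7 | step 20 | methyl 3-{[(5S,6S)-5-bromo-6-[(3R,4S,7R)-3-bromo-7-hydroxy-4,8-dimethyl-4-(triethylsilyloxy)non-8-en-1-yl]-2,6-dimethylcyclohex-1-en-1-yl]methyl}-4-(triisopropylsilyloxy)benzoate (C14' epimer of 27) | C=C(C)[C@H](O)CC[C@](C)(O[Si](CC)(CC)CC)[C@H](Br)CC[C@]1(C)[C@@H](Br)CCC(C)=C1Cc1cc(ccc1O[Si](C(C)C)(C(C)C)C(C)C)C(=O)OC
F8 | step 20 | benzoic acid corresponding to F7 (C14' epimer of 28) | C=C(C)[C@H](O)CC[C@](C)(O[Si](CC)(CC)CC)[C@H](Br)CC[C@]1(C)[C@@H](Br)CCC(C)=C1Cc1cc(ccc1O[Si](C(C)C)(C(C)C)C(C)C)C(=O)O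
F9 | step 21 | macrolactone with (CH3)2C(OH)– on C14' (aryl OSi(i-Pr)3, C11' OSiEt3; 6'S,7'S,10'R,11'S,14'S) | CC1=C2Cc3cc(ccc3O[Si](C(C)C)(C(C)C)C(C)C)C(=O)O[C@H](C(C)(C)O)CC[C@](C)(O[Si](CC)(CC)CC)[C@H](Br)CC[C@]2(C)[C@@H](Br)CC1
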